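## Retrosynthetic overview
1. 10 ⇒ 8: both C–O bonds of ring C (C3–OH and O1–C2) are cut back to the E-enone of chalcone 8 plus one oxygen atom of H2O2. The forward step is an enantioselective epoxidation followed by 6-endo opening by the 2'-OH.
2. 8 ⇒ 3 + 6: the Cα=Cβ bond comes from a Claisen–Schmidt condensation without protecting groups.
3. 3 ⇒ 1 + 2, and 6 ⇒ 4 + two equivalents of 2: the aryl–prenyl bonds come from phenoxide C-alkylation.
4. Ring order: rings A and B are bought. Ring C is the only ring built, and it closes in the last step together with both stereocentres.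

Assumption: the facial sense of the scandium catalyst on this new substrate class cannot be known in advance. The route is written with the ligand antipode that gives the (αR,βS)-epoxide. Both antipodes are available from L- or D-pipecolic acid. The outcome is checked by chiral HPLC, by CD, and by J(2,3) of about 11–12 Hz for the trans isomer.

## Route

Step 1
Reactants: 1 2,4-dihydroxyacetophenone; 2 prenyl bromide (1-bromo-3-methylbut-2-ene)
Product: 3 1-[2,4-dihydroxy-3-(3-methylbut-2-enyl)phenyl]ethanone
Conditions: KOH (1.1 equiv), H2O, 0 °C to rt, 12 h, 2 (1.0 equiv) added dropwise; 1 M HCl; SiO2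
Reagents that add atoms: none
Why: This is an aqueous phenoxide C-alkylation: water shields the phenoxide oxygen by hydrogen bonding, so the allylic bromide is attacked by carbon, preferentially at C3, the most nucleophilic position because it lies between both oxygens (expected 30–40 % after removal of the 5-prenyl and O-prenyl isomers; no stereocentre is formed).

Step 2
Reactants: 4 4-hydroxybenzaldehyde; 2 prenyl bromide (2.4 equiv)
Product: 6 4-hydroxy-3,5-bis(3-methylbut-2-enyl)benzaldehyde, via monoprenyl aldehyde 5 (not isolated)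
Conditions: KOH (2.5 equiv), H2O, 0 °C to rt, 36 h, base and 2 added in two portions; 1 M HCl; SiO2
Reagents that add atoms: none
Why: The same aqueous phenoxide C-alkylation runs twice at the two equivalent ortho positions (para is blocked by CHO), and the neutral O-prenyl ethers are removed by base extraction (expected 25–35 %; no stereocentre is formed).

Step 3
Reactants: 3 1-[2,4-dihydroxy-3-(3-methylbut-2-enyl)phenyl]ethanone; 6 4-hydroxy-3,5-bis(3-methylbut-2-enyl)benzaldehyde
Product: 8 (E)-2',4',4-trihydroxy-3',3,5-triprenylchalcone (sophoradin), via aldol adduct 7 (not isolated)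
Conditions: 50 % aq. KOH (12 equiv), EtOH, Ar, rt to 40 °C, 48–72 h; 1 M HCl to pH 4–5 at 0 °C
Reagents that add atoms: none
Why: This is a Claisen–Schmidt aldol condensation: excess KOH forms the methyl ketone enolate alongside the phenoxides, aldehyde 6 cannot enolise, and E1cB loss of water from 7 gives the conjugated E-enone, while the prenyl groups are inert to base.

Step 4
Reactants: 8 (E)-2',4',4-trihydroxy-3',3,5-triprenylchalcone
Product: 10 (2R,3R)-3,7-dihydroxy-2-[4-hydroxy-3,5-bis(3-methylbut-2-enyl)phenyl]-8-(3-methylbut-2-enyl)-2,3-dihydrochromen-4-one, via chalcone epoxide 9 (not isolated)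
Conditions: Sc(OTf)3 (5 mol%), chiral N,N'-dioxide ligand [propane-1,3-diyl-bridged bis(pipecolic acid 2,6-diisopropylanilide N-oxide)] (5.5 mol%), 2,6-di-tert-butylpyridine (10 mol%), 30 % aq. H2O2 (1.5 equiv, syringe pump), THF, 30 °C, Ar, dark, 24–36 h; aq. Na2S2O3
Reagents that add atoms: hydrogen peroxide, OO
Why: Proposed new method: a non-basic, catalytic enantioselective Algar–Flynn–Oyamada-type annulation; the redox-inert trivalent scandium ion sits in the pocket of the C2-symmetric N,N'-dioxide ligand and binds 8 at two points through the 2'-O/C=O chelate, which fixes the s-cis enone and leaves one face open; a scandium-bound hydroperoxide adds to Cβ and the enolate closes on the O–O bond (Weitz–Scheffer epoxidation) to give the (αR,βS)-epoxide 9, which sets the future C3 as R; no bulk phenoxide is formed, so the enone is not switched off by phenoxide donation, the nucleophilic peroxide leaves the three electron-rich prenyl alkenes alone, and the hindered pyridine traps stray TfOH that could cyclise the o-prenylphenols; the same Lewis acid then loosens the p-hydroxybenzylic Cβ–O bond of 9 and the neighbouring 2'-oxygen attacks Cβ 6-endo from the back (βS becomes 2R), forming O1–C2 and ring C as the 2,3-trans isomer; even a partly SN1-like opening would close to the same diequatorial trans product because the untouched C3 centre directs it, and the missing 6'-substituent disfavours 5-exo closure; the closest known reaction types are the N,N'-dioxide/Sc(OTf)3-catalysed H2O2 epoxidation of simple non-phenolic chalcones, the racemic base-mediated Algar–Flynn–Oyamada reaction and the acid-induced cyclisation of 2'-hydroxychalcone epoxides, none of which has been shown as one enantioselective event on a free 2'-hydroxychalcone.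

## Compound list
1 | 2,4-dihydroxyacetophenone | CC(=O)c1ccc(O)cc1O | starting material
2 | prenyl bromide (1-bromo-3-methylbut-2-ene) | CC(C)=CCBr | starting material
3 | 1-[2,4-dihydroxy-3-(3-methylbut-2-enyl)phenyl]ethanone | CC(=O)c1ccc(O)c(CC=C(C)C)c1O | intermediate
4 | 4-hydroxybenzaldehyde | O=Cc1ccc(O)cc1 | starting material
5 | 4-hydroxy-3-(3-methylbut-2-enyl)benzaldehyde (not isolated) | O=Cc1ccc(O)c(CC=C(C)C)c1 | intermediate
6 | 4-hydroxy-3,5-bis(3-methylbut-2-enyl)benzaldehyde | O=Cc1cc(CC=C(C)C)c(O)c(CC=C(C)C)c1 | intermediate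
7 | racemic aldol adduct, 1-[2,4-dihydroxy-3-prenylphenyl]-3-hydroxy-3-[4-hydroxy-3,5-diprenylphenyl]propan-1-one (not isolated) | CC(C)=CCc1cc(C(O)CC(=O)c2ccc(O)c(CC=C(C)C)c2O)cc(CC=C(C)C)c1O | intermediate
8 | (E)-1-[2,4-dihydroxy-3-(3-methylbut-2-enyl)phenyl]-3-[4-hydroxy-3,5-bis(3-methylbut-2-enyl)phenyl]prop-2-en-1-one (sophoradin) | CC(C)=CCc1cc(/C=C/C(=O)c2ccc(O)c(CC=C(C)C)c2O)cc(CC=C(C)C)c1O | intermediate
9 | [2,4-dihydroxy-3-(3-methylbut-2-enyl)phenyl]{(2R,3S)-3-[4-hydroxy-3,5-bis(3-methylbut-2-enyl)phenyl]oxiran-2-yl}methanone, trans epoxide (not isolated) | CC(C)=CCc1c(O)ccc(C(=O)[C@@H]2O[C@H]2c3cc(CC=C(C)C)c(O)c(CC=C(C)C)c3)c1O | intermediate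
10 | (2R,3R)-3,7-dihydroxy-2-[4-hydroxy-3,5-bis(3-methylbut-2-enyl)phenyl]-8-(3-methylbut-2-enyl)-2,3-dihydrochromen-4-one (2,3-trans) | CC(C)=CCc1cc([C@H]2Oc3c(ccc(O)c3CC=C(C)C)C(=O)[C@@H]2O)cc(CC=C(C)C)c1O | target

## Step count and risks
Total steps: 4. Longest linear sequence: 3 (1 → 3 → 8 → 10, or 4 → 6 → 8 → 10).

**Most likely to fail: step 4 (the new step).**
- Risks:
  - peroxide addition to the donor-rich enone may be slow;
  - the phenols or the α-hydroxyketone product may tie up the catalyst;
  - the Lewis acid may isomerise 8 to the flavanone;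
  - the aroyl group may migrate in 9;
  - the product may be over-oxidised to the flavonol;
  - the ee may be insufficient.
- Fallback (known chemistry, protecting-group based): it sets out from 8. All three phenols are capped with MOMCl (NaH, DMF, 0 °C) to give tris-MOM chalcone F1. A Juliá–Colonna epoxidation (poly-L-leucine, urea–H2O2, DBU, THF, rt) is nucleophilic and spares the prenyl groups, and it gives the (αR,βS) tris-MOM chalcone epoxide F2. Treatment with 1–2 M HCl in MeOH at 40–45 °C removes the three MOM groups. The liberated 2'-OH (compound 9) then opens the epoxide at Cβ with inversion. The fallback comes back to the route at 10, and ee is upgraded by crystallisation if needed.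

**Second: step 3.**
- Risks: the phenoxide of 6 is a poor electrophile and 3 must be deprotonated three times, so conversion may stall. Partial closure to the flavanone can also occur on acidification.
- Fallback: it sets out from 3 and 6 and removes the phenoxide deactivation. Ketone 3 is capped selectively at the non-chelated 4-OH (MOMCl, K2CO3, acetone) to give 2-hydroxy-4-(methoxymethoxy)-3-prenylacetophenone F3. Aldehyde 6 is capped (MOMCl, iPr2NEt, CH2Cl2) to give 4-(methoxymethoxy)-3,5-diprenylbenzaldehyde F4. Their Claisen–Schmidt condensation (KOH, EtOH/H2O, rt) gives bis-MOM chalcone F5. Mild HCl/MeOH (rt to 40 °C) comes back to the route at 8.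

**Third: step 2.**
- Risks: a statistical mixture of mono-C-, di-C- and O-prenylated products, and hence a low yield of 6.
- Fallback: it sets out from 4 and replaces ambident alkylation by site-defined cross-coupling. Br2 (2.1 equiv, AcOH) gives 3,5-dibromo-4-hydroxybenzaldehyde F6. Ac2O/pyridine gives 2,6-dibromo-4-formylphenyl acetate F7. A double Stille coupling with tributyl(3-methylbut-2-enyl)stannane and the zerovalent palladium catalyst Pd(PPh3)4 (DMF, 90 °C) gives 4-formyl-2,6-diprenylphenyl acetate F8. K2CO3/MeOH comes back to the route at 6.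

## Further compounds
F1 | step 4 | tris-MOM chalcone, (E)-1-[2,4-bis(methoxymethoxy)-3-prenylphenyl]-3-[4-(methoxymethoxy)-3,5-diprenylphenyl]prop-2-en-1-one | CC(C)=CCc1cc(/C=C/C(=O)c2ccc(OCOC)c(CC=C(C)C)c2OCOC)cc(CC=C(C)C)c1OCOC
F2 | step 4 | (2R,3S) tris-MOM chalcone epoxide (trans) | COCOc1ccc(C(=O)[C@@H]2O[C@H]2c3cc(CC=C(C)C)c(OCOC)c(CC=C(C)C)c3)c(OCOC)c1CC=C(C)C
F3 | step 3 | 1-[2-hydroxy-4-(methoxymethoxy)-3-(3-methylbut-2-enyl)phenyl]ethanone | CC(=O)c1ccc(OCOC)c(CC=C(C)C)c1O
F4 | step 3 | 4-(methoxymethoxy)-3,5-bis(3-methylbut-2-enyl)benzaldehyde | COCOc1c(CC=C(C)C)cc(C=O)cc1CC=C(C)C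
F5 | step 3 | bis-MOM chalcone, (E)-1-[2-hydroxy-4-(methoxymethoxy)-3-prenylphenyl]-3-[4-(methoxymethoxy)-3,5-diprenylphenyl]prop-2-en-1-one | CC(C)=CCc1cc(/C=C/C(=O)c2ccc(OCOC)c(CC=C(C)C)c2O)cc(CC=C(C)C)c1OCOC
F6 | step 2 | 3,5-dibromo-4-hydroxybenzaldehyde | O=Cc1cc(Br)c(O)c(Br)c1
F7 | step 2 | 2,6-dibromo-4-formylphenyl acetate | CC(=O)Oc1c(Br)cc(C=O)cc1Br
F8 | step 2 | 4-formyl-2,6-bis(3-methylbut-2-enyl)phenyl acetate | CC(=O)Oc1c(CC=C(C)C)cc(C=O)cc1CC=C(C)C
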